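## The problem

- Target 27 is an isoflavone whose ring A is a hexasubstituted benzene. O1, the C5 hydroxyl and the C7 hydroxyl alternate with three carbon substituents: the carbonyl carbon C4 on C4a, a prenyl group on C6, and an (R)-2-hydroxy-3-methylbut-3-enyl chain on C8.
- The first difficulty is regiochemical. Two different five-carbon chains must sit on the two carbons flanking the C7 oxygen, and ring C must be fused so that the correct phloroglucinol oxygen becomes O1.
- The only stereocentre is the carbinol carbon C2'' of the C8 chain (R; OH > isopropenyl > CH2Ar > H). It is remote from everything else, so nothing in the skeleton can control it and it must come from a chiral catalyst or reagent.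
- Several groups will not survive rough treatment. The prenyl group lies between two phenols and closes to a chroman under protic acid. The isopropenyl carbinol can ionise, rearrange or be trapped by the C7 hydroxyl under acid. The chromone is opened at C2 by hydroxide or amines. Three alkenes rule out hydrogenolysis.
- The four phenols therefore need one kind of protecting group that tolerates organolithium, palladium and chromium chemistry and comes off without protic acid.
- The feature that makes the key step possible lies in ring A before ring C exists. It is then a phloroglucinol triether that is mirror-symmetric about the axis through O1 and C6. Once one of its two equivalent ortho carbons carries iodine (the later C8), C4a is the only unsubstituted carbon ortho to O1. C4a is activated ortho and para by the two acetal oxygens, so an acyl cation tethered through O1–C2=C3 can close only there.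

## Retrosynthesis

**27 from 25.** The four aryl O–CH2OMe bonds are cut. Methoxymethyl ethers are kept throughout because they direct the lithiation that places the prenyl group, they survive base, organometallics and palladium, and they can be exchanged for silyl ethers under buffered aprotic conditions. Benzyl ethers would need hydrogenolysis, methyl ethers a boron halide, and silyl ethers would not survive the basic vinylic substitution. The forward step must remove four acetals without protic acid.

**25 from 23 and 24.** The C2''–C3'' bond between the carbinol carbon and the isopropenyl carbon is cut. Cutting C1''–C2'' instead would require an aryl-metal to open a vinyl epoxide, which invites allylic transposition and cannot coexist with the chromone. Cutting C8–C1'' with the complete chiral chain would need a β-oxygenated alkyl-metal. The chosen cut leaves arylacetaldehyde 23 without a stereocentre and 2-bromopropene 24. The forward reaction must be non-basic, because 23 enolises easily, and must be catalyst-controlled.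

**23 from 22, and 22 from 20 and 21.** The C8–C1'' bond is cut. The two-carbon aldehyde arrives as enol ether 22 by cross-coupling of aryl iodide 20 with boronate 21. The iodine at C8 in 20 is the handle, and the same atom made C4a the only site of ring closure one step earlier. The forward steps need a coupling at a doubly ortho-substituted iodide and a hydrolysis that leaves the acetals alone.

**20 from 18 (key disconnection).** The C4–C4a bond is cut, with acid chloride 19 as the reactive form. The neighbouring cut at O1–C2 leads to a deoxybenzoin, which must first be made by C-acylation of a phloroglucinol under strong Lewis acid and must then choose between two ortho oxygens. A cut at C3–C1' would need a chromone bearing two different halogens. With C4–C4a as the last ring bond, O1 is already attached, so the orientation of ring C is fixed. Precursor 18 has no ring C and falls apart into a phenol and a three-carbon aryl unit. The forward reaction must acylate C4a without free acid.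

**18 from 17, and 17 from 8 and 16.** The ester C–O bond of 17 is cut first, then the O1–C2 bond. A 2-(trimethylsilyl)ethyl ester is chosen because fluoride cleaves it, whereas hydroxide could add to C2 and expel the phenoxide. The O1–C2 bond comes from substitution of phenol 8 at the β-carbon of enol tosylate 16. Conjugate addition of 8 to an arylpropiolate would put the aryl group on C2 and give a flavone. The forward reaction must attack carbon and keep the Z geometry, which places the carboxyl carbon cis to the aryloxy group.

**8 from 7, 7 from 6, 6 from 3 and 4, 3 from 2, 2 from 1.** The C8–I bond, the O–Si bond, the C6–C1 bond of the prenyl group, the Si–O bond and two acetal bonds are cut in turn. Phenol 7 is mirror-symmetric, so its iodination gives one product. Silyl ether 3 is lithiated between its two acetal oxygens, which is exactly where the prenyl group belongs. The material goes back to phloroglucinol 1 and prenyl bromide 4. The only unselective step is the first, the bis-protection of 1.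

**16 from 15, 15 from 12 and 13, 12 from 11, 11 from 9.** The O–S bond, the C2–C3 bond (formyl carbon to benzylic carbon), the ester bond and the acetal bonds are cut. Ring B with both oxygens is bought intact as acid 9, and C2 comes from methyl formate 13. The forward sequence must give the Z enol tosylate, which a lithium chelate of the enolate should ensure.

## Roads not taken

**Alternative 1:** Ring C would be assembled from a ring A benzodioxinone A2 and the morpholine enamine A3 of the ring B arylacetaldehyde, cutting C3–C4 and O1–C2 together. Photolysis of A2 would release an ortho-quinone ketene, the enamine would add in a [4+2] sense, and loss of the amine would give the fully protected target A1.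

- Merits: two bonds and the ring form in one convergent, neutral step. The stereocentre is already in place, made on a simple arene, and only deprotection remains after the key step. In both respects this road is better than the chosen one, which needs four steps after ring closure and sets the stereocentre on the most valuable intermediate.
- Weak points: A2 is a hexasubstituted salicylate carrying both chains, the chiral silyl ether and the carboxyl carbon. Its synthesis repeats the ring A work of the chosen route and adds an ortho-carboxylation and the acetonide. The photolysis must run in the presence of two alkenes. The eliminated amine is itself a ketene trap and a nucleophile for C2 of the product. The nucleophilic carbon of A3 is benzylic and flanked by an ortho acetal.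
- Comparison: the chosen plan offers a ring A partner (8) made in five steps by symmetry, a ground-state ring closure of a known class, and no amine liberated next to a chromone.

**Alternative 2:** Ring A would be built last on a preformed pyranone by a Danheiser benzannulation. Irradiation and heating of the pyranonyl diazo ketone A5 with the prenyl-bearing siloxyalkyne A6 would form C8–C8a by Wolff shift and C5–C6, C7–C8 and C4a–C5 by cycloaddition and electrocyclisation. The product would be the 5-hydroxy-7-silyloxy isoflavone A4.

- Merits: the mechanism dictates the position of every ring A substituent, so no symmetry argument and no blocking group is needed. The stereocentre is carried in from A5. The C5 and C7 oxygens emerge differentiated. In regiochemical certainty this road is at least as good as the chosen one.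
- Weak points: the carbene from A5 has an adjacent CH2 group, so 1,2-hydrogen shift to an enone competes with the Wolff rearrangement. The vinylketene sits three atoms from an isopropenyl group and must survive heating. The 6π closure has to engage a pyranone double bond. Both A5 and A6 need multistep syntheses of their own, one of them enantioselective.
- Comparison: the chosen plan offers cheap achiral building blocks, ionic and palladium chemistry throughout, and a shorter count. It accepts in return that the stereocentre is set late.

**Alternative 3:** Ring B would be made last by the same benzannulation. Wolff rearrangement of the chromon-3-yl enone diazo ketone A8 and addition to triisopropylsiloxyacetylene A9 would form C5'–C6', C2'–C3', C4'–C5' and C1'–C2', giving A7 with a free 2'-hydroxyl and a silylated 4'-oxygen.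

- Merits: the conditions are mild and the two ring B oxygens come out differentiated.
- Weak points: ring B is the simplest part of the molecule and is commercially available intact as 9, so the annulation is spent where it is least needed. A8 already contains the whole of rings A and C with both chains and the stereocentre, so the real problem is left unsolved and merely moved. Installing a diazo ketone beside the electrophilic C2=C3 bond of a chromone, and irradiating it next to the chromone chromophore, add further risk.
- Comparison: the only respect in which it is better is the differentiation of the ring B oxygens, which the target does not require. The chosen plan is shorter and addresses ring A directly.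

Key step: step 12

Remark on the chemistry: the vinylic substitution of step 10 is assumed to retain the alkene geometry, as is usual for a sulfonate leaving group on the β-carbon of an acrylate. The antipode of the chromium ligand in step 15 is the one that delivers the isopropenyl group to the Si face of 23; this assignment is to be checked on a model arylacetaldehyde and by Mosher ester analysis.

## Route

Step 1
Reactants: 1 phloroglucinol
Product: 2 3,5-bis(methoxymethoxy)phenol
Conditions: MOMCl (2 equiv), iPr2NEt, CH2Cl2/DMF, 0 °C → rt
Reagents that add atoms: chloromethyl methyl ether, COCCl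
Why: O-alkylation of the phenol with an α-chloro ether; with two equivalents the bis-ether should be the main component of a statistical mixture and is separated by chromatography, the mono-ether being resubmitted.

Step 2
Reactants: 2 3,5-bis(methoxymethoxy)phenol
Product: 3 [3,5-bis(methoxymethoxy)phenoxy]triisopropylsilane
Conditions: iPr3SiCl, imidazole, DMF, rt
Reagents that add atoms: chlorotriisopropylsilane, CC(C)[Si](Cl)(C(C)C)C(C)C
Why: Imidazole-mediated silylation of a phenol; the bulky silyl ether withstands n-BuLi and is a poor director, which leaves the position between the acetals as the site of lithiation.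

Step 3
Reactants: 3 [3,5-bis(methoxymethoxy)phenoxy]triisopropylsilane; 4 prenyl bromide (1-bromo-3-methylbut-2-ene)
Product: 6 [3,5-bis(methoxymethoxy)-4-(3-methylbut-2-enyl)phenoxy]triisopropylsilane, via aryllithium 5 (not isolated)
Conditions: n-BuLi, THF, 0 °C; CuI (10 mol%), then 4, –78 °C → rt
Reagents that add atoms: n-butyllithium, [Li]CCCC (lithium in 5 only)
Why: Directed ortho-metalation at the carbon chelated by both acetal oxygens, then copper-mediated alkylation of the aryl anion, which should couple at the primary carbon of 4 without allylic transposition.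

Step 4
Reactants: 6 [3,5-bis(methoxymethoxy)-4-(3-methylbut-2-enyl)phenoxy]triisopropylsilane
Product: 7 3,5-bis(methoxymethoxy)-4-(3-methylbut-2-enyl)phenol
Conditions: Bu4NF, THF, 0 °C; aq. NH4Cl
Reagents that add atoms: none
Why: Fluoride cleavage of the aryl silyl ether; acetals and the alkene are inert to fluoride.

Step 5
Reactants: 7 3,5-bis(methoxymethoxy)-4-(3-methylbut-2-enyl)phenol
Product: 8 2-iodo-3,5-bis(methoxymethoxy)-4-(3-methylbut-2-enyl)phenol
Conditions: I2 (1.0 equiv), NaHCO3, THF/H2O, 0 °C
Reagents that add atoms: iodine, II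
Why: Electrophilic iodination of a phenoxide ortho to oxygen; the two ortho carbons of 7 are equivalent by mirror symmetry and the para carbon is blocked, so one equivalent should give a single mono-iodide faster than iodine adds to the prenyl alkene.

Step 6
Reactants: 9 2,4-dihydroxyphenylacetic acid
Product: 11 2-[2,4-bis(methoxymethoxy)phenyl]acetic acid, via tris(methoxymethyl) derivative 10 (not isolated)
Conditions: MOMCl (3.5 equiv), iPr2NEt, CH2Cl2, 0 °C → rt; then LiOH, THF/H2O, rt; cold dilute HCl to pH 4
Reagents that add atoms: chloromethyl methyl ether, COCCl; lithium hydroxide, [Li+].[OH-]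
Why: Exhaustive alkylation with the chloro ether, then saponification of the methoxymethyl ester, which as an acylal-type ester is far more labile to hydroxide than the two aryl acetals.

Step 7
Reactants: 11 2-[2,4-bis(methoxymethoxy)phenyl]acetic acid
Product: 12 2-(trimethylsilyl)ethyl 2-[2,4-bis(methoxymethoxy)phenyl]acetate
Conditions: 2-(trimethylsilyl)ethanol, EDC·HCl, DMAP (cat.), CH2Cl2, 0 °C → rt
Reagents that add atoms: 2-(trimethylsilyl)ethanol, C[Si](C)(C)CCO
Why: Steglich-type carbodiimide esterification; this ester is chosen because fluoride will later cleave it without any nucleophile attacking C2 of the acrylate.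

Step 8
Reactants: 12 2-(trimethylsilyl)ethyl 2-[2,4-bis(methoxymethoxy)phenyl]acetate; 13 methyl formate
Product: 15 2-(trimethylsilyl)ethyl (Z)-2-[2,4-bis(methoxymethoxy)phenyl]-3-hydroxyprop-2-enoate (enol form of the α-formyl ester), via lithium enolate 14 (not isolated)
Conditions: LiN(iPr)2 (2.2 equiv), THF, –78 °C; then 13, –78 → –20 °C; aq. NH4Cl
Reagents that add atoms: lithium diisopropylamide, CC(C)[N-]C(C)C.[Li+] (lithium in 14 only)
Why: Crossed Claisen condensation of a preformed ester enolate with a formate; preforming the enolate at low temperature keeps methoxide from exchanging the silylethyl ester, and the product should exist as the hydrogen-bonded enol.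

Step 9
Reactants: 15 2-(trimethylsilyl)ethyl (Z)-2-[2,4-bis(methoxymethoxy)phenyl]-3-hydroxyprop-2-enoate
Product: 16 2-(trimethylsilyl)ethyl (Z)-2-[2,4-bis(methoxymethoxy)phenyl]-3-(4-methylphenylsulfonyloxy)prop-2-enoate
Conditions: TsCl, N-methylimidazole, LiOH, CH2Cl2, 0 °C → rt
Reagents that add atoms: 4-methylbenzenesulfonyl chloride, Cc1ccc(S(=O)(=O)Cl)cc1
Why: O-sulfonylation of the enolate with N-methylimidazole as sulfonyl-transfer catalyst; the lithium chelate holds the enolate oxygen cis to the ester carbonyl, so the Z enol tosylate should result.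

Step 10
Reactants: 8 2-iodo-3,5-bis(methoxymethoxy)-4-(3-methylbut-2-enyl)phenol; 16 2-(trimethylsilyl)ethyl (Z)-2-[2,4-bis(methoxymethoxy)phenyl]-3-(4-methylphenylsulfonyloxy)prop-2-enoate
Product: 17 2-(trimethylsilyl)ethyl (Z)-2-[2,4-bis(methoxymethoxy)phenyl]-3-[2-iodo-3,5-bis(methoxymethoxy)-4-(3-methylbut-2-enyl)phenoxy]prop-2-enoate
Conditions: Cs2CO3, MeCN, 0 °C → rt (16 in slight excess)
Reagents that add atoms: none
Why: Nucleophilic vinylic substitution by addition–elimination: the phenoxide adds to the β-carbon of the acrylate and tosylate leaves, expected with retention of the Z geometry; a slight excess of 16 leaves no free phenoxide to re-add and scramble the alkene.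

Step 11
Reactants: 17 2-(trimethylsilyl)ethyl (Z)-2-[2,4-bis(methoxymethoxy)phenyl]-3-[2-iodo-3,5-bis(methoxymethoxy)-4-(3-methylbut-2-enyl)phenoxy]prop-2-enoate
Product: 18 (Z)-2-[2,4-bis(methoxymethoxy)phenyl]-3-[2-iodo-3,5-bis(methoxymethoxy)-4-(3-methylbut-2-enyl)phenoxy]prop-2-enoic acid
Conditions: Bu4NF, THF, 0 °C → rt; aq. NaH2PO4
Reagents that add atoms: none
Why: Fluoride-induced fragmentation of the 2-(trimethylsilyl)ethyl ester to carboxylate, ethene and the silyl fluoride; no hydroxide is present that could add to C2 and expel the phenoxide, and the buffered work-up spares the acetals.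

Step 12
Reactants: 18 (Z)-2-[2,4-bis(methoxymethoxy)phenyl]-3-[2-iodo-3,5-bis(methoxymethoxy)-4-(3-methylbut-2-enyl)phenoxy]prop-2-enoic acid
Product: 20 8-iodo-5,7-bis(methoxymethoxy)-3-[2,4-bis(methoxymethoxy)phenyl]-6-(3-methylbut-2-enyl)chromen-4-one, via acid chloride 19 (not isolated)
Conditions: 1-chloro-N,N,2-trimethylprop-1-en-1-amine (1.05 equiv), CH2Cl2, 0 °C, volatiles removed; then AgOTf, 2,6-di-tert-butylpyridine, CH2Cl2, –40 → 0 °C
Reagents that add atoms: 1-chloro-N,N,2-trimethylprop-1-en-1-amine, CC(C)=C(Cl)N(C)C (chlorine in 19 only)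
Why: The chloroenamine turns 18 into acid chloride 19 under neutral conditions, and AgOTf then abstracts chloride to give an acyl triflate or acyl cation that is stabilised as a vinylogous system by the oxygen on C2. The closest known reaction type is the Friedel–Crafts cyclisation of 3-aryloxyacrylic acids to chromones, run here through an acyl triflate instead of a protic or aluminium-based promoter. Ring C closes as a six-membered ring by intramolecular electrophilic aromatic substitution: the acyl carbon C4, held cis to the aryloxy group in the Z alkene, attacks C4a (exo with respect to the C≡O unit), and the hindered pyridine takes the proton from the arenium ion. No stereocentre is formed. Regioselectivity is secured by the substrate, because C8 carries iodine and C4a is the only free carbon ortho to O1, ortho and para to the two acetal oxygens. Chemoselectivity rests on the absence of free acid, since the pyridine buffers the triflic acid and so spares the acetals and the prenyl alkene, and on removing surplus chloroenamine before the silver salt is added, so that no keteniminium ion forms that could add to the prenyl group. Any E isomer present in 18 is expected to reach the reactive geometry because the acyl cation has ketene–oxocarbenium character, which lowers the barrier to rotation about C2–C3.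

Step 13
Reactants: 20 8-iodo-5,7-bis(methoxymethoxy)-3-[2,4-bis(methoxymethoxy)phenyl]-6-(3-methylbut-2-enyl)chromen-4-one; 21 (E)-2-(2-ethoxyvinyl)-4,4,5,5-tetramethyl-1,3,2-dioxaborolane
Product: 22 8-[(E)-2-ethoxyvinyl]-5,7-bis(methoxymethoxy)-3-[2,4-bis(methoxymethoxy)phenyl]-6-(3-methylbut-2-enyl)chromen-4-one
Conditions: Pd(OAc)2 (5 mol%), SPhos (10 mol%), K3PO4, THF/H2O, 60 °C
Reagents that add atoms: none
Why: Suzuki–Miyaura coupling; the electron-rich biarylphosphine should allow oxidative addition of the doubly ortho-substituted iodide to zerovalent palladium, and phosphate is too weak a base to open the chromone.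

Step 14
Reactants: 22 8-[(E)-2-ethoxyvinyl]-5,7-bis(methoxymethoxy)-3-[2,4-bis(methoxymethoxy)phenyl]-6-(3-methylbut-2-enyl)chromen-4-one
Product: 23 2-{5,7-bis(methoxymethoxy)-3-[2,4-bis(methoxymethoxy)phenyl]-6-(3-methylbut-2-enyl)-4-oxochromen-8-yl}acetaldehyde
Conditions: 1 M aq. HCl, THF, 0 °C → rt, short reaction time; NaHCO3 quench
Reagents that add atoms: water, O
Why: Acid-catalysed hydrolysis of an enol ether by rate-limiting protonation at carbon, which in dilute aqueous acid at or below room temperature should be much faster than ionisation of the aryl methoxymethyl acetals; 23 is used at once.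

Step 15
Reactants: 23 2-{5,7-bis(methoxymethoxy)-3-[2,4-bis(methoxymethoxy)phenyl]-6-(3-methylbut-2-enyl)-4-oxochromen-8-yl}acetaldehyde; 24 2-bromopropene
Product: 25 8-[(2R)-2-hydroxy-3-methylbut-3-enyl]-5,7-bis(methoxymethoxy)-3-[2,4-bis(methoxymethoxy)phenyl]-6-(3-methylbut-2-enyl)chromen-4-one
Conditions: CrCl2 (10 mol%), chiral 2-(2-methanesulfonamidophenyl)oxazoline ligand (11 mol%), 1,8-bis(dimethylamino)naphthalene (11 mol%), NiCl2(2,9-dimethyl-1,10-phenanthroline) (2 mol%), Mn, LiCl, Cp2ZrCl2, MeCN, rt; aq. work-up
Reagents that add atoms: none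
Why: Catalytic asymmetric Nozaki–Hiyama–Kishi reaction: nickel activates 24, the isopropenyl group passes to the ligand-bound chromium and adds to the Si face of the aldehyde, so the (R) stereocentre is set by the catalyst alone. The non-basic organochromium reagent tolerates the enolisable aldehyde, the chromone and the acetals.

Step 16
Reactants: 25 8-[(2R)-2-hydroxy-3-methylbut-3-enyl]-5,7-bis(methoxymethoxy)-3-[2,4-bis(methoxymethoxy)phenyl]-6-(3-methylbut-2-enyl)chromen-4-one
Product: 27 3-(2,4-dihydroxyphenyl)-5,7-dihydroxy-8-[(2R)-2-hydroxy-3-methylbut-3-enyl]-6-(3-methylbut-2-enyl)chromen-4-one, via pentakis(trimethylsilyl) ether 26 (not isolated)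
Conditions: TMSOTf, 2,2'-bipyridyl, MeCN, 0 °C → rt; then H2O, rt
Reagents that add atoms: trimethylsilyl trifluoromethanesulfonate, C[Si](C)(C)OS(=O)(=O)C(F)(F)F (silicon in 26 only)
Why: Silyl triflate with 2,2'-bipyridyl converts aryl methoxymethyl ethers into aryl silyl ethers under buffered aprotic conditions, and water then hydrolyses all silyl ethers, including the one on the carbinol. No protic acid is present that could close the prenyl group onto a phenol or ionise the allylic alcohol, so the stereocentre is untouched.

## Compound list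

1 | phloroglucinol | Oc1cc(O)cc(O)c1 | starting material
2 | 3,5-bis(methoxymethoxy)phenol | COCOc1cc(O)cc(OCOC)c1 | intermediate
3 | [3,5-bis(methoxymethoxy)phenoxy]triisopropylsilane | COCOc1cc(O[Si](C(C)C)(C(C)C)C(C)C)cc(OCOC)c1 | intermediate
4 | prenyl bromide (1-bromo-3-methylbut-2-ene) | CC(C)=CCBr | starting material
5 | [2,6-bis(methoxymethoxy)-4-(triisopropylsilyloxy)phenyl]lithium | [Li]c1c(OCOC)cc(O[Si](C(C)C)(C(C)C)C(C)C)cc1OCOC | intermediate
6 | [3,5-bis(methoxymethoxy)-4-(3-methylbut-2-enyl)phenoxy]triisopropylsilane | CC(C)=CCc1c(OCOC)cc(O[Si](C(C)C)(C(C)C)C(C)C)cc1OCOC | intermediate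
7 | 3,5-bis(methoxymethoxy)-4-(3-methylbut-2-enyl)phenol | CC(C)=CCc1c(OCOC)cc(O)cc1OCOC | intermediate
8 | 2-iodo-3,5-bis(methoxymethoxy)-4-(3-methylbut-2-enyl)phenol | CC(C)=CCc1c(OCOC)cc(O)c(I)c1OCOC | intermediate
9 | 2,4-dihydroxyphenylacetic acid | O=C(O)Cc1ccc(O)cc1O | starting material
10 | methoxymethyl 2-[2,4-bis(methoxymethoxy)phenyl]acetate | COCOC(=O)Cc1ccc(OCOC)cc1OCOC | intermediate
11 | 2-[2,4-bis(methoxymethoxy)phenyl]acetic acid | O=C(O)Cc1ccc(OCOC)cc1OCOC | intermediate
12 | 2-(trimethylsilyl)ethyl 2-[2,4-bis(methoxymethoxy)phenyl]acetate | C[Si](C)(C)CCOC(=O)Cc1ccc(OCOC)cc1OCOC | intermediate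
13 | methyl formate | COC=O | starting material
14 | lithium enolate of 12 | [Li]OC(=Cc1ccc(OCOC)cc1OCOC)OCC[Si](C)(C)C | intermediate
15 | 2-(trimethylsilyl)ethyl (Z)-2-[2,4-bis(methoxymethoxy)phenyl]-3-hydroxyprop-2-enoate | C[Si](C)(C)CCOC(=O)/C(=C\O)c1ccc(OCOC)cc1OCOC | intermediate
16 | 2-(trimethylsilyl)ethyl (Z)-2-[2,4-bis(methoxymethoxy)phenyl]-3-(4-methylphenylsulfonyloxy)prop-2-enoate | C[Si](C)(C)CCOC(=O)/C(=C\OS(=O)(=O)c1ccc(C)cc1)c1ccc(OCOC)cc1OCOC | intermediate
17 | 2-(trimethylsilyl)ethyl (Z)-2-[2,4-bis(methoxymethoxy)phenyl]-3-[2-iodo-3,5-bis(methoxymethoxy)-4-(3-methylbut-2-enyl)phenoxy]prop-2-enoate | C[Si](C)(C)CCOC(=O)/C(=C\Oc1cc(OCOC)c(CC=C(C)C)c(OCOC)c1I)c1ccc(OCOC)cc1OCOC | intermediate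
18 | (Z)-2-[2,4-bis(methoxymethoxy)phenyl]-3-[2-iodo-3,5-bis(methoxymethoxy)-4-(3-methylbut-2-enyl)phenoxy]prop-2-enoic acid | OC(=O)/C(=C\Oc1cc(OCOC)c(CC=C(C)C)c(OCOC)c1I)c1ccc(OCOC)cc1OCOC | intermediate
19 | (Z)-2-[2,4-bis(methoxymethoxy)phenyl]-3-[2-iodo-3,5-bis(methoxymethoxy)-4-(3-methylbut-2-enyl)phenoxy]prop-2-enoyl chloride | ClC(=O)/C(=C\Oc1cc(OCOC)c(CC=C(C)C)c(OCOC)c1I)c1ccc(OCOC)cc1OCOC | intermediate
20 | 8-iodo-5,7-bis(methoxymethoxy)-3-[2,4-bis(methoxymethoxy)phenyl]-6-(3-methylbut-2-enyl)chromen-4-one | Ic1c(OCOC)c(CC=C(C)C)c(OCOC)c2c(=O)c(-c3ccc(OCOC)cc3OCOC)coc12 | intermediate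
21 | (E)-2-(2-ethoxyvinyl)-4,4,5,5-tetramethyl-1,3,2-dioxaborolane | CCO/C=C/B1OC(C)(C)C(C)(C)O1 | starting material
22 | 8-[(E)-2-ethoxyvinyl]-5,7-bis(methoxymethoxy)-3-[2,4-bis(methoxymethoxy)phenyl]-6-(3-methylbut-2-enyl)chromen-4-one | CCO/C=C/c1c(OCOC)c(CC=C(C)C)c(OCOC)c2c(=O)c(-c3ccc(OCOC)cc3OCOC)coc12 | intermediate
23 | 2-{5,7-bis(methoxymethoxy)-3-[2,4-bis(methoxymethoxy)phenyl]-6-(3-methylbut-2-enyl)-4-oxochromen-8-yl}acetaldehyde | O=CCc1c(OCOC)c(CC=C(C)C)c(OCOC)c2c(=O)c(-c3ccc(OCOC)cc3OCOC)coc12 | intermediate
24 | 2-bromopropene | C=C(C)Br | starting material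
25 | 8-[(2R)-2-hydroxy-3-methylbut-3-enyl]-5,7-bis(methoxymethoxy)-3-[2,4-bis(methoxymethoxy)phenyl]-6-(3-methylbut-2-enyl)chromen-4-one | C=C(C)[C@H](O)Cc1c(OCOC)c(CC=C(C)C)c(OCOC)c2c(=O)c(-c3ccc(OCOC)cc3OCOC)coc12 | intermediate
26 | pentakis(trimethylsilyl) ether of 27 (four aryl silyl ethers and the (R)-carbinol silyl ether) | C=C(C)[C@H](O[Si](C)(C)C)Cc1c(O[Si](C)(C)C)c(CC=C(C)C)c(O[Si](C)(C)C)c2c(=O)c(-c3ccc(O[Si](C)(C)C)cc3O[Si](C)(C)C)coc12 | intermediate
27 | 3-(2,4-dihydroxyphenyl)-5,7-dihydroxy-8-[(2R)-2-hydroxy-3-methylbut-3-enyl]-6-(3-methylbut-2-enyl)chromen-4-one | C=C(C)[C@H](O)Cc1c(O)c(CC=C(C)C)c(O)c2c(=O)c(-c3ccc(O)cc3O)coc12 | target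

## Step count and least certain steps

Total: 16 steps. Longest linear sequence: 12 steps (steps 1–5 and 10–16, from phloroglucinol 1). The ring B branch (steps 6–9) joins at step 10.

**Step 12 (key step).** The acyl triflate may attack an acetal oxygen and cleave it before it finds C4a, or material that has drifted to the E geometry may fail to rotate into the reactive conformation.
Fallback, from 7 back to 20, closing the same C4–C4a bond with the polarity reversed:
- Phenol 7 is iodinated twice (two equivalents of I2, NaHCO3) to give 2,6-diiodo-3,5-bis(methoxymethoxy)-4-(3-methylbut-2-enyl)phenol F1.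
- F1 is joined to 16 as in step 10 to give 2-(trimethylsilyl)ethyl (Z)-2-[2,4-bis(methoxymethoxy)phenyl]-3-[2,6-diiodo-3,5-bis(methoxymethoxy)-4-(3-methylbut-2-enyl)phenoxy]prop-2-enoate F2.
- One equivalent of iPrMgCl·LiCl in THF at –40 °C exchanges one of the two equivalent iodines. The arylmagnesium adds to the ester carbonyl in a Parham-type cyclisation and expels the silylethoxide. The remaining iodine is then the C8 iodine of 20.

**Step 10.** The phenoxide may attack sulfur (sulfonyl transfer) instead of the β-carbon, and reversible addition of phenoxide may erode the Z geometry.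
Fallback, from 15 back to 17: the enol 15 is converted with chloromethylene-dimethyliminium chloride (from oxalyl chloride and DMF, buffered with 2,6-lutidine) into 2-(trimethylsilyl)ethyl (Z)-3-chloro-2-[2,4-bis(methoxymethoxy)phenyl]prop-2-enoate F3. The Z isomer is drawn; the geometry obtained from this chlorination is not known in advance, and any E isomer formed alongside is separated. With chloride as leaving group only carbon can be attacked, and substitution by the cesium salt of 8 gives 17.

**Step 14.** Partial loss of the acetal on the C7 oxygen would let the freed phenol close onto the aldehyde to a benzofuran.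
Fallback, from 20 back to 23, with no acid at any point:
- 20 is coupled with vinylboronic acid pinacol ester under the conditions of step 13 to give 8-vinyl-5,7-bis(methoxymethoxy)-3-[2,4-bis(methoxymethoxy)phenyl]-6-(3-methylbut-2-enyl)chromen-4-one F4.
- Hydroboration with 9-borabicyclo[3.3.1]nonane, which takes the terminal alkene ahead of the trisubstituted one, and oxidation with NaBO3·4H2O give 8-(2-hydroxyethyl)-5,7-bis(methoxymethoxy)-3-[2,4-bis(methoxymethoxy)phenyl]-6-(3-methylbut-2-enyl)chromen-4-one F5.
- Dess–Martin oxidation gives 23.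

**Step 15.** Facial selectivity may be poor with a hindered, easily enolised arylacetaldehyde, and 2-bromopropene may be activated slowly.
Fallback, from 23 back to 25:
- The same coupling without chiral ligand (CrCl2, catalytic NiCl2, DMF) gives racemic 8-(2-hydroxy-3-methylbut-3-enyl)-5,7-bis(methoxymethoxy)-3-[2,4-bis(methoxymethoxy)phenyl]-6-(3-methylbut-2-enyl)chromen-4-one F6.
- Dess–Martin oxidation gives 5,7-bis(methoxymethoxy)-3-[2,4-bis(methoxymethoxy)phenyl]-6-(3-methylbut-2-enyl)-8-(3-methyl-2-oxobut-3-enyl)chromen-4-one F7.
- Corey–Bakshi–Shibata reduction with the (S)-methyl oxazaborolidine and catecholborane at low temperature should give 25, with the isopropenyl group acting as the larger substituent. The chromone carbonyl, a vinylogous ester, should not be reduced.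

**Step 16.** Exchange of four acetals may be incomplete, or the triflate salts may ionise the allylic carbinol and close the prenyl group onto a phenol.
Fallback, from 20 back to 27, moving the acid-requiring deprotection to a stage without the allylic alcohol:
- The acetals of 20 are removed with HCl in methanol to give 3-(2,4-dihydroxyphenyl)-5,7-dihydroxy-8-iodo-6-(3-methylbut-2-enyl)chromen-4-one F8.
- Acetic anhydride and pyridine give its tetraacetate F9.
- Coupling with 21 under anhydrous conditions gives the 8-[(E)-2-ethoxyvinyl] tetraacetate F10.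
- Acid hydrolysis, to which aryl acetates are indifferent, gives the aldehyde tetraacetate F11.
- The chromium-catalysed addition of 24 gives the (R)-alcohol tetraacetate F12.
- K2CO3 in methanol at 0 °C then removes the acetates and gives 27 under conditions that touch neither the prenyl group nor the allylic alcohol.

## Further compounds

F1 | step 12 | 2,6-diiodo-3,5-bis(methoxymethoxy)-4-(3-methylbut-2-enyl)phenol | CC(C)=CCc1c(OCOC)c(I)c(O)c(I)c1OCOC
F2 | step 12 | 2-(trimethylsilyl)ethyl (Z)-2-[2,4-bis(methoxymethoxy)phenyl]-3-[2,6-diiodo-3,5-bis(methoxymethoxy)-4-(3-methylbut-2-enyl)phenoxy]prop-2-enoate | C[Si](C)(C)CCOC(=O)/C(=C\Oc1c(I)c(OCOC)c(CC=C(C)C)c(OCOC)c1I)c1ccc(OCOC)cc1OCOC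
F3 | step 10 | 2-(trimethylsilyl)ethyl (Z)-3-chloro-2-[2,4-bis(methoxymethoxy)phenyl]prop-2-enoate | C[Si](C)(C)CCOC(=O)/C(=C\Cl)c1ccc(OCOC)cc1OCOC
F4 | step 14 | 8-vinyl-5,7-bis(methoxymethoxy)-3-[2,4-bis(methoxymethoxy)phenyl]-6-(3-methylbut-2-enyl)chromen-4-one | C=Cc1c(OCOC)c(CC=C(C)C)c(OCOC)c2c(=O)c(-c3ccc(OCOC)cc3OCOC)coc12
F5 | step 14 | 8-(2-hydroxyethyl)-5,7-bis(methoxymethoxy)-3-[2,4-bis(methoxymethoxy)phenyl]-6-(3-methylbut-2-enyl)chromen-4-one | OCCc1c(OCOC)c(CC=C(C)C)c(OCOC)c2c(=O)c(-c3ccc(OCOC)cc3OCOC)coc12
F6 | step 15 | racemic 8-(2-hydroxy-3-methylbut-3-enyl)-5,7-bis(methoxymethoxy)-3-[2,4-bis(methoxymethoxy)phenyl]-6-(3-methylbut-2-enyl)chromen-4-one | C=C(C)C(O)Cc1c(OCOC)c(CC=C(C)C)c(OCOC)c2c(=O)c(-c3ccc(OCOC)cc3OCOC)coc12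
F7 | step 15 | 5,7-bis(methoxymethoxy)-3-[2,4-bis(methoxymethoxy)phenyl]-6-(3-methylbut-2-enyl)-8-(3-methyl-2-oxobut-3-enyl)chromen-4-one | C=C(C)C(=O)Cc1c(OCOC)c(CC=C(C)C)c(OCOC)c2c(=O)c(-c3ccc(OCOC)cc3OCOC)coc12
F8 | step 16 | 3-(2,4-dihydroxyphenyl)-5,7-dihydroxy-8-iodo-6-(3-methylbut-2-enyl)chromen-4-one | Ic1c(O)c(CC=C(C)C)c(O)c2c(=O)c(-c3ccc(O)cc3O)coc12
F9 | step 16 | 3-(2,4-diacetoxyphenyl)-5,7-diacetoxy-8-iodo-6-(3-methylbut-2-enyl)chromen-4-one | Ic1c(OC(C)=O)c(CC=C(C)C)c(OC(C)=O)c2c(=O)c(-c3ccc(OC(C)=O)cc3OC(C)=O)coc12
F10 | step 16 | 3-(2,4-diacetoxyphenyl)-5,7-diacetoxy-8-[(E)-2-ethoxyvinyl]-6-(3-methylbut-2-enyl)chromen-4-one | CCO/C=C/c1c(OC(C)=O)c(CC=C(C)C)c(OC(C)=O)c2c(=O)c(-c3ccc(OC(C)=O)cc3OC(C)=O)coc12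
F11 | step 16 | 2-[3-(2,4-diacetoxyphenyl)-5,7-diacetoxy-6-(3-methylbut-2-enyl)-4-oxochromen-8-yl]acetaldehyde | O=CCc1c(OC(C)=O)c(CC=C(C)C)c(OC(C)=O)c2c(=O)c(-c3ccc(OC(C)=O)cc3OC(C)=O)coc12
F12 | step 16 | 3-(2,4-diacetoxyphenyl)-5,7-diacetoxy-8-[(2R)-2-hydroxy-3-methylbut-3-enyl]-6-(3-methylbut-2-enyl)chromen-4-one | C=C(C)[C@H](O)Cc1c(OC(C)=O)c(CC=C(C)C)c(OC(C)=O)c2c(=O)c(-c3ccc(OC(C)=O)cc3OC(C)=O)coc12
A1 | alternative 1 | fully protected target: 8-[(2R)-2-(tert-butyldimethylsilyloxy)-3-methylbut-3-enyl]-5,7-bis(methoxymethoxy)-3-[2,4-bis(methoxymethoxy)phenyl]-6-(3-methylbut-2-enyl)chromen-4-one | C=C(C)[C@H](O[Si](C)(C)C(C)(C)C)Cc1c(OCOC)c(CC=C(C)C)c(OCOC)c2c(=O)c(-c3ccc(OCOC)cc3OCOC)coc12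
A2 | alternative 1 | 8-[(2R)-2-(tert-butyldimethylsilyloxy)-3-methylbut-3-enyl]-5,7-bis(methoxymethoxy)-2,2-dimethyl-6-(3-methylbut-2-enyl)-1,3-benzodioxin-4-one | CC1(C)OC(=O)c2c(OCOC)c(CC=C(C)C)c(OCOC)c(C[C@@H](O[Si](C)(C)C(C)(C)C)C(C)=C)c2O1
A3 | alternative 1 | 4-[(E)-2-[2,4-bis(methoxymethoxy)phenyl]vinyl]morpholine | COCOc1ccc(/C=C/N2CCOCC2)c(OCOC)c1
A4 | alternative 2 | 8-[(2R)-2-(tert-butyldimethylsilyloxy)-3-methylbut-3-enyl]-5-hydroxy-3-[2,4-bis(methoxymethoxy)phenyl]-6-(3-methylbut-2-enyl)-7-(triisopropylsilyloxy)chromen-4-one | C=C(C)[C@H](O[Si](C)(C)C(C)(C)C)Cc1c(O[Si](C(C)C)(C(C)C)C(C)C)c(CC=C(C)C)c(O)c2c(=O)c(-c3ccc(OCOC)cc3OCOC)coc12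
A5 | alternative 2 | 2-[(4R)-4-(tert-butyldimethylsilyloxy)-2-diazo-5-methylhex-5-enoyl]-5-[2,4-bis(methoxymethoxy)phenyl]pyran-4-one | C=C(C)[C@H](O[Si](C)(C)C(C)(C)C)CC(=[N+]=[N-])C(=O)c1cc(=O)c(-c2ccc(OCOC)cc2OCOC)co1
A6 | alternative 2 | triisopropyl(5-methylhex-4-en-1-ynyloxy)silane | CC(C)=CCC#CO[Si](C(C)C)(C(C)C)C(C)C
A7 | alternative 3 | 8-[(2R)-2-(tert-butyldimethylsilyloxy)-3-methylbut-3-enyl]-3-[2-hydroxy-4-(triisopropylsilyloxy)phenyl]-5,7-bis(methoxymethoxy)-6-(3-methylbut-2-enyl)chromen-4-one | C=C(C)[C@H](O[Si](C)(C)C(C)(C)C)Cc1c(OCOC)c(CC=C(C)C)c(OCOC)c2c(=O)c(-c3ccc(O[Si](C(C)C)(C(C)C)C(C)C)cc3O)coc12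
A8 | alternative 3 | 8-[(2R)-2-(tert-butyldimethylsilyloxy)-3-methylbut-3-enyl]-3-[(E)-4-diazo-3-oxobut-1-enyl]-5,7-bis(methoxymethoxy)-6-(3-methylbut-2-enyl)chromen-4-one | C=C(C)[C@H](O[Si](C)(C)C(C)(C)C)Cc1c(OCOC)c(CC=C(C)C)c(OCOC)c2c(=O)c(/C=C/C(=O)C=[N+]=[N-])coc12
A9 | alternative 3 | ethynyloxytriisopropylsilane | C#CO[Si](C(C)C)(C(C)C)C(C)C
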